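**Synthesis proposal for CNP0313672.1: ring A carried as a phenol, ring B closed by a dearomatizing epoxide opening**

Cuts: C12–C13 (diene arm, Suzuki–Miyaura coupling with chloroprene), C4–C23 (hydroxymethyl, enolate trapping), C9–C10 (ring B, dearomatizing epoxide opening), C11=C12 (Wittig) and C6–C7 (benzylation of dilithiated prenol).
Enabling feature: in ring A the acetoxy carbon C3 lies para to the methyl-bearing quaternary C10 (C10–C1–C2–C3–C4–C5), so ring A is a masked 2,4-dimethylphenol; the tertiary carbinol C8 is next to C9 with C8–O anti to C9–C10, which is what backside opening of a cis C8–C9 epoxide by C10 leaves behind.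
Forward order: ring A is the benzene ring of the starting acid; the C7–C11 unit is joined as a Z allylic alcohol; ring B closes in step 10; ring A is then reduced and functionalised stepwise; the diene is attached last at C12.
Stereochemistry: C8 and C9 come from Sharpless epoxidation of the Z olefin (C9 inverted in step 10), C10 from the chair closure, C5 and C4 from Li/NH3 reduction and hydroxymethylation anti to the C10 methyl, and C3 from axial hydride delivery.

Key step: step 10

Remark: labdane numbering is used (ring A = C1–C5 and C10, ring B = C5–C10, side chain C11–C16, C4 hydroxymethyl = C23); the SMILES is read as 3R,4S,5S,8S,9R,10R, an enantio-type labdane epimeric at C9.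

**Route**

Step 1
Reactants: 1 3-methoxy-2-methylbenzoic acid
Product: 2 3-methoxy-2,6-dimethylbenzoic acid
Conditions: Pd(OAc)2 (10 mol %), MeB(OH)2, Ag2CO3, benzoquinone, K2HPO4, t-BuOH, 100 °C
Reagents that add atoms: methylboronic acid, CB(O)O
Why: Carboxylate-directed palladium-catalysed ortho C–H methylation with a methylboron reagent, for which only one ortho position is free, so the regiochemistry is fixed.

Step 2
Reactants: 2 3-methoxy-2,6-dimethylbenzoic acid
Product: 3 (3-methoxy-2,6-dimethylphenyl)methanol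
Conditions: LiAlH4, THF, 0 °C → reflux; aqueous work-up
Reagents that add atoms: none
Why: Hydride reduction of the hindered benzoic acid to the benzylic alcohol, which the aryl methyl ether tolerates.

Step 3
Reactants: 3 (3-methoxy-2,6-dimethylphenyl)methanol
Product: 4 3-(bromomethyl)-2,4-dimethylphenol
Conditions: BBr3 (2.5 equiv), CH2Cl2, −78 → 0 °C; H2O
Reagents that add atoms: boron tribromide, BrB(Br)Br
Why: Lewis-acid cleavage of the aryl methyl ether with concurrent conversion of the benzylic alcohol into the bromide, the usual outcome for meta-methoxybenzyl alcohols, in which no quinone methide can form.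

Step 4
Reactants: 4 3-(bromomethyl)-2,4-dimethylphenol
Product: 5 [3-(bromomethyl)-2,4-dimethylphenoxy]tri(propan-2-yl)silane
Conditions: TIPSOTf, 2,6-lutidine, CH2Cl2, −78 → 0 °C
Reagents that add atoms: triisopropylsilyl trifluoromethanesulfonate, CC(C)[Si](OS(=O)(=O)C(F)(F)F)(C(C)C)C(C)C
Why: Silylation of the phenol with a silyl triflate and a hindered, non-nucleophilic base that does not alkylate on the benzylic bromide.

Step 5
Reactants: 5 [3-(bromomethyl)-2,4-dimethylphenoxy]tri(propan-2-yl)silane; 6 3-methylbut-2-en-1-ol (prenol)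
Product: 8 (2Z)-5-{2,6-dimethyl-3-[tri(propan-2-yl)silyloxy]phenyl}-3-methylpent-2-en-1-ol, via dilithiated prenol 7 (not isolated)
Conditions: 6 (1.5 equiv), n-BuLi (2.0 equiv per 6), TMEDA, Et2O, 0 °C → rt; then 5, THF, −78 °C → rt; H2O
Reagents that add atoms: none
Why: Alkoxide-directed metalation of prenol at the methyl group cis to CH2OLi followed by SN2 benzylation at the terminal allyl carbon forms C6–C7 and gives the Z (nerol-type) trisubstituted olefin, in which C7 is cis to C11.

Step 6
Reactants: 8 (2Z)-5-{2,6-dimethyl-3-[tri(propan-2-yl)silyloxy]phenyl}-3-methylpent-2-en-1-ol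
Product: 9 [(2R,3S)-3-(2-{2,6-dimethyl-3-[tri(propan-2-yl)silyloxy]phenyl}ethyl)-3-methyloxiran-2-yl]methanol
Conditions: Ti(OiPr)4 (10 mol %), D-(−)-diethyl tartrate (14 mol %), t-BuOOH, 4 Å MS, CH2Cl2, −20 °C
Reagents that add atoms: tert-butyl hydroperoxide, CC(C)(C)OO
Why: Sharpless asymmetric epoxidation, in which the titanium D-(−)-tartrate complex delivers oxygen to the face that makes C9 R and C8 S (the sense opposite to that of L-(+)-tartrate on nerol-type substrates, to be confirmed by correlation).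

Step 7
Reactants: 9 [(2R,3S)-3-(2-{2,6-dimethyl-3-[tri(propan-2-yl)silyloxy]phenyl}ethyl)-3-methyloxiran-2-yl]methanol
Product: 10 (2S,3S)-3-(2-{2,6-dimethyl-3-[tri(propan-2-yl)silyloxy]phenyl}ethyl)-3-methyloxirane-2-carbaldehyde
Conditions: SO3·pyridine, DMSO, i-Pr2NEt, CH2Cl2, 0 °C
Reagents that add atoms: none
Why: Parikh–Doering oxidation, a mild activated-DMSO oxidation that spares the epoxide and the aryl silyl ether and does not epimerise the epoxide carbon (the descriptor changes only through priorities).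

Step 8
Reactants: 10 (2S,3S)-3-(2-{2,6-dimethyl-3-[tri(propan-2-yl)silyloxy]phenyl}ethyl)-3-methyloxirane-2-carbaldehyde
Product: 11 (3-{2-[(2S,3R)-3-ethenyl-2-methyloxiran-2-yl]ethyl}-2,4-dimethylphenoxy)tri(propan-2-yl)silane
Conditions: Ph3PCH3Br, KN(SiMe3)2, THF, −78 → 0 °C
Reagents that add atoms: methyltriphenylphosphonium bromide, C[P+](c1ccccc1)(c1ccccc1)c1ccccc1.[Br-]
Why: Wittig methylenation of the epoxy aldehyde with the non-stabilised ylide installs C12 and makes C9 allylic.

Step 9
Reactants: 11 (3-{2-[(2S,3R)-3-ethenyl-2-methyloxiran-2-yl]ethyl}-2,4-dimethylphenoxy)tri(propan-2-yl)silane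
Product: 12 3-{2-[(2S,3R)-3-ethenyl-2-methyloxiran-2-yl]ethyl}-2,4-dimethylphenol
Conditions: n-Bu4NF, AcOH (1:1), THF, 0 °C; pH 7 buffer; used at once
Reagents that add atoms: none
Why: Fluoride cleavage of the aryl silyl ether, buffered with acetic acid so that the phenoxide is protonated immediately and the vinyl epoxide meets neither strong acid nor free base before step 10.

Step 10
Reactants: 12 3-{2-[(2S,3R)-3-ethenyl-2-methyloxiran-2-yl]ethyl}-2,4-dimethylphenol
Product: 14 (4aS,5R,6S)-5-ethenyl-6-hydroxy-1,4a,6-trimethyl-5,6,7,8-tetrahydronaphthalen-2(4aH)-one, via potassium phenoxide 13 (not isolated)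
Conditions: t-BuOK (1.1 equiv), t-BuOH (0.005 M), 25 → 80 °C; H2O
Reagents that add atoms: none
Why: Proposed new method: the potassium phenoxide attacks through its para carbon C10 the allylic epoxide carbon C9 from the side opposite the C9–O bond, so that C9–C10 forms with inversion at C9, the C8 alkoxide is released and ring A becomes the cross-conjugated cyclohexa-2,5-dienone. The closest known reaction type is the base-mediated intramolecular para C-alkylation of phenoxides by tethered halides or sulfonates (Ar2-6 alkylative dearomatization), taken together with the known endo-selective SN2 opening of vinyl and trisubstituted epoxides by carbon nucleophiles at the less substituted carbon. Ring B (C5–C6–C7–C8–C9–C10) closes in a 6-endo-tet epoxide opening. C9 is fixed by the stereospecific inversion and C8 is carried over from the epoxide, while C10 is set by the chair transition state: the epoxide ring holds C8–O anti to the forming bond (equatorial), which places the C8 methyl and the vinyl group axial and the C10 methyl anti to the vinyl group, whereas the C10 epimer could only arise through a boat. The step needs C- over O-alkylation, para (C10) over ortho (C4) attack and 6-endo over 5-exo opening: O-alkylation would demand a meta-bridged medium ring, C8 is fully substituted while C9 is secondary and allylic, both C4 and C10 carry methyl groups so no rearomatisation channel exists, and hydrogen-bonded solvation of the phenoxide oxygen together with the greater stability of the cross-conjugated dienone should direct the attack to C10. tert-Butanol also protonates the tertiary alkoxide so that the opening is not reversed, and the epoxide strain pays for the loss of aromaticity.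

Step 11
Reactants: 14 (4aS,5R,6S)-5-ethenyl-6-hydroxy-1,4a,6-trimethyl-5,6,7,8-tetrahydronaphthalen-2(4aH)-one
Product: 15 (4aS,5R,6S)-5-ethenyl-6-hydroxy-1,4a,6-trimethyl-4,4a,5,6,7,8-hexahydronaphthalen-2(3H)-one
Conditions: [(Ph3P)CuH]6 (0.4 equiv), H2O, benzene, rt
Reagents that add atoms: none
Why: Copper hydride conjugate reduction delivers hydride to the unhindered β-carbon C1 of the disubstituted enone arm, while the fully substituted β-carbon C5 and the isolated vinyl group do not react, and protonation of the copper enolate at C2 leaves the 4-methyl-4-en-3-one.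

Step 12
Reactants: 15 (4aS,5R,6S)-5-ethenyl-6-hydroxy-1,4a,6-trimethyl-4,4a,5,6,7,8-hexahydronaphthalen-2(3H)-one
Product: 17 (1S,4aR,5R,6S,8aS)-5-ethenyl-6-hydroxy-1-(hydroxymethyl)-1,4a,6-trimethyloctahydronaphthalen-2(1H)-one, via dilithium enolate alkoxide 16 (not isolated)
Conditions: Li (2.2 equiv), NH3(l)/THF, −78 °C; NH3 evaporated; THF, −78 °C, CH2O (g, from paraformaldehyde); aq NH4Cl
Reagents that add atoms: formaldehyde, C=O
Why: Dissolving-metal (Birch-type) reduction of the enone protonates C5 axially, anti to the C10 methyl, giving the trans-fused C3–C4 lithium enolate (the C8 hydroxyl serves as the proton source), which monomeric formaldehyde hydroxymethylates regiospecifically at C4 from the face away from the C10 methyl (enolate aldol; CH2OH equatorial, C4 methyl axial).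

Step 13
Reactants: 17 (1S,4aR,5R,6S,8aS)-5-ethenyl-6-hydroxy-1-(hydroxymethyl)-1,4a,6-trimethyloctahydronaphthalen-2(1H)-one
Product: 18 (1S,4aR,5R,6S,8aS)-1-{[tert-butyl(dimethyl)silyl]oxymethyl}-5-ethenyl-6-hydroxy-1,4a,6-trimethyloctahydronaphthalen-2(1H)-one
Conditions: TBSCl, imidazole, DMF, 0 °C (crude 17 used directly)
Reagents that add atoms: tert-butyl(chloro)dimethylsilane, CC(C)(C)[Si](C)(C)Cl
Why: Selective silylation of the primary hydroxyl in the presence of the tertiary one, done at once to block retro-aldol loss of formaldehyde from the β-hydroxy ketone.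

Step 14
Reactants: 18 (1S,4aR,5R,6S,8aS)-1-{[tert-butyl(dimethyl)silyl]oxymethyl}-5-ethenyl-6-hydroxy-1,4a,6-trimethyloctahydronaphthalen-2(1H)-one
Product: 19 (1S,2R,4aR,5R,6S,8aS)-1-{[tert-butyl(dimethyl)silyl]oxymethyl}-5-ethenyl-1,4a,6-trimethyldecahydronaphthalene-2,6-diol
Conditions: NaBH4, MeOH, 0 °C
Reagents that add atoms: none
Why: Borohydride reduction of the C3 ketone next to the quaternary C4 proceeds by axial hydride delivery, as in 4,4-disubstituted 3-keto trans-decalins, and sets the equatorial C3 alcohol (3R).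

Step 15
Reactants: 19 (1S,2R,4aR,5R,6S,8aS)-1-{[tert-butyl(dimethyl)silyl]oxymethyl}-5-ethenyl-1,4a,6-trimethyldecahydronaphthalene-2,6-diol
Product: 20 (1S,2R,4aR,5R,6S,8aS)-1-{[tert-butyl(dimethyl)silyl]oxymethyl}-5-ethenyl-6-hydroxy-1,4a,6-trimethyldecahydronaphthalen-2-yl acetate
Conditions: Ac2O, pyridine, DMAP (cat.), CH2Cl2, 0 °C → rt
Reagents that add atoms: acetic anhydride, CC(=O)OC(C)=O
Why: DMAP-catalysed acylation of the secondary equatorial alcohol, under which the hindered tertiary C8 hydroxyl is not acylated.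

Step 16
Reactants: 20 (1S,2R,4aR,5R,6S,8aS)-1-{[tert-butyl(dimethyl)silyl]oxymethyl}-5-ethenyl-6-hydroxy-1,4a,6-trimethyldecahydronaphthalen-2-yl acetate; 21 2-chlorobuta-1,3-diene (chloroprene)
Product: 23 (1S,2R,4aR,5R,6S,8aS)-1-{[tert-butyl(dimethyl)silyl]oxymethyl}-6-hydroxy-1,4a,6-trimethyl-5-(3-methylidenepent-4-en-1-yl)decahydronaphthalen-2-yl acetate, via B-alkyl-9-BBN borane 22 (not isolated)
Conditions: 9-BBN (2.5 equiv), THF, 0 °C → rt; then H2O, K3PO4 (3 M aq), 21 (5 equiv), Pd(OAc)2 (5 mol %), 2-dicyclohexylphosphino-2′,6′-dimethoxybiphenyl (10 mol %), 40 °C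
Reagents that add atoms: none
Why: Anti-Markovnikov hydroboration of the monosubstituted alkene places boron on C12, and B-alkyl Suzuki–Miyaura coupling with the alkenyl chloride under a bulky electron-rich phosphine palladium catalyst forms C12–C13 and delivers the 2-substituted butadiene, which is introduced only now because it would not survive the dissolving-metal step.

Step 17
Reactants: 23 (1S,2R,4aR,5R,6S,8aS)-1-{[tert-butyl(dimethyl)silyl]oxymethyl}-6-hydroxy-1,4a,6-trimethyl-5-(3-methylidenepent-4-en-1-yl)decahydronaphthalen-2-yl acetate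
Product: 24 (1S,2R,4aR,5R,6S,8aS)-6-hydroxy-1-(hydroxymethyl)-1,4a,6-trimethyl-5-(3-methylidenepent-4-en-1-yl)decahydronaphthalen-2-yl acetate
Conditions: HF·pyridine, pyridine, THF, 0 °C → rt
Reagents that add atoms: none
Why: Fluoride cleavage of the primary silyl ether under buffered, mildly acidic conditions that avoid base-induced acetyl migration from O-3 to the primary oxygen and leave the diene and the tertiary alcohol intact.

**Compound list**

1 | 3-methoxy-2-methylbenzoic acid | COc1cccc(C(=O)O)c1C | starting material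
2 | 3-methoxy-2,6-dimethylbenzoic acid | COc1ccc(C)c(C(=O)O)c1C | intermediate
3 | (3-methoxy-2,6-dimethylphenyl)methanol | COc1ccc(C)c(CO)c1C | intermediate
4 | 3-(bromomethyl)-2,4-dimethylphenol | Cc1ccc(O)c(C)c1CBr | intermediate
5 | [3-(bromomethyl)-2,4-dimethylphenoxy]tri(propan-2-yl)silane | Cc1ccc(O[Si](C(C)C)(C(C)C)C(C)C)c(C)c1CBr | intermediate
6 | 3-methylbut-2-en-1-ol (prenol) | CC(C)=CCO | starting material
7 | dilithiated prenol, lithium (2Z)-4-lithio-3-methylbut-2-en-1-olate | [Li]C/C(C)=C\CO[Li] | intermediate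
8 | (2Z)-5-{2,6-dimethyl-3-[tri(propan-2-yl)silyloxy]phenyl}-3-methylpent-2-en-1-ol | Cc1ccc(O[Si](C(C)C)(C(C)C)C(C)C)c(C)c1CC/C(C)=C\CO | intermediate
9 | [(2R,3S)-3-(2-{2,6-dimethyl-3-[tri(propan-2-yl)silyloxy]phenyl}ethyl)-3-methyloxiran-2-yl]methanol | Cc1ccc(O[Si](C(C)C)(C(C)C)C(C)C)c(C)c1CC[C@]1(C)O[C@@H]1CO | intermediate
10 | (2S,3S)-3-(2-{2,6-dimethyl-3-[tri(propan-2-yl)silyloxy]phenyl}ethyl)-3-methyloxirane-2-carbaldehyde | Cc1ccc(O[Si](C(C)C)(C(C)C)C(C)C)c(C)c1CC[C@]1(C)O[C@@H]1C=O | intermediate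
11 | (3-{2-[(2S,3R)-3-ethenyl-2-methyloxiran-2-yl]ethyl}-2,4-dimethylphenoxy)tri(propan-2-yl)silane | Cc1ccc(O[Si](C(C)C)(C(C)C)C(C)C)c(C)c1CC[C@]1(C)O[C@@H]1C=C | intermediate
12 | 3-{2-[(2S,3R)-3-ethenyl-2-methyloxiran-2-yl]ethyl}-2,4-dimethylphenol | Cc1ccc(O)c(C)c1CC[C@]1(C)O[C@@H]1C=C | intermediate
13 | potassium 3-{2-[(2S,3R)-3-ethenyl-2-methyloxiran-2-yl]ethyl}-2,4-dimethylphenoxide | Cc1ccc([O-])c(C)c1CC[C@]1(C)O[C@@H]1C=C.[K+] | intermediate
14 | (4aS,5R,6S)-5-ethenyl-6-hydroxy-1,4a,6-trimethyl-5,6,7,8-tetrahydronaphthalen-2(4aH)-one | C=C[C@@H]1[C@]2(C)C=CC(=O)C(C)=C2CC[C@]1(C)O | intermediate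
15 | (4aS,5R,6S)-5-ethenyl-6-hydroxy-1,4a,6-trimethyl-4,4a,5,6,7,8-hexahydronaphthalen-2(3H)-one | C=C[C@@H]1[C@]2(C)CCC(=O)C(C)=C2CC[C@]1(C)O | intermediate
16 | dilithium enolate alkoxide of the trans-fused ketone (C3–C4 enolate, C8 alkoxide) | C=C[C@@H]1[C@]2(C)CCC(O[Li])=C(C)[C@H]2CC[C@]1(C)O[Li] | intermediate
17 | (1S,4aR,5R,6S,8aS)-5-ethenyl-6-hydroxy-1-(hydroxymethyl)-1,4a,6-trimethyloctahydronaphthalen-2(1H)-one | C=C[C@@H]1[C@]2(C)CCC(=O)[C@](C)(CO)[C@H]2CC[C@]1(C)O | intermediate
18 | (1S,4aR,5R,6S,8aS)-1-{[tert-butyl(dimethyl)silyl]oxymethyl}-5-ethenyl-6-hydroxy-1,4a,6-trimethyloctahydronaphthalen-2(1H)-one | C=C[C@@H]1[C@]2(C)CCC(=O)[C@](C)(CO[Si](C)(C)C(C)(C)C)[C@H]2CC[C@]1(C)O | intermediate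
19 | (1S,2R,4aR,5R,6S,8aS)-1-{[tert-butyl(dimethyl)silyl]oxymethyl}-5-ethenyl-1,4a,6-trimethyldecahydronaphthalene-2,6-diol | C=C[C@@H]1[C@]2(C)CC[C@@H](O)[C@](C)(CO[Si](C)(C)C(C)(C)C)[C@H]2CC[C@]1(C)O | intermediate
20 | (1S,2R,4aR,5R,6S,8aS)-1-{[tert-butyl(dimethyl)silyl]oxymethyl}-5-ethenyl-6-hydroxy-1,4a,6-trimethyldecahydronaphthalen-2-yl acetate | C=C[C@@H]1[C@]2(C)CC[C@@H](OC(C)=O)[C@](C)(CO[Si](C)(C)C(C)(C)C)[C@H]2CC[C@]1(C)O | intermediate
21 | 2-chlorobuta-1,3-diene (chloroprene) | C=CC(Cl)=C | starting material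
22 | (1S,2R,4aR,5R,6S,8aS)-5-[2-(9-borabicyclo[3.3.1]nonan-9-yl)ethyl]-1-{[tert-butyl(dimethyl)silyl]oxymethyl}-6-hydroxy-1,4a,6-trimethyldecahydronaphthalen-2-yl acetate | C1CCC2CCCC1B2CC[C@@H]3[C@]4(C)CC[C@@H](OC(C)=O)[C@](C)(CO[Si](C)(C)C(C)(C)C)[C@H]4CC[C@]3(C)O | intermediate
23 | (1S,2R,4aR,5R,6S,8aS)-1-{[tert-butyl(dimethyl)silyl]oxymethyl}-6-hydroxy-1,4a,6-trimethyl-5-(3-methylidenepent-4-en-1-yl)decahydronaphthalen-2-yl acetate | C=CC(=C)CC[C@@H]1[C@]2(C)CC[C@@H](OC(C)=O)[C@](C)(CO[Si](C)(C)C(C)(C)C)[C@H]2CC[C@]1(C)O | intermediate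
24 | (1S,2R,4aR,5R,6S,8aS)-6-hydroxy-1-(hydroxymethyl)-1,4a,6-trimethyl-5-(3-methylidenepent-4-en-1-yl)decahydronaphthalen-2-yl acetate (CNP0313672.1) | C=CC(=C)CC[C@@H]1[C@]2(C)CC[C@@H](OC(C)=O)[C@](C)(CO)[C@H]2CC[C@]1(C)O | target

**Step count and risks**

Total step count: 17. Longest linear sequence: 17 steps (1 to 24); 6 and 21 are purchased and enter in steps 5 and 16.

Steps most likely to fail:

1. Step 10 (proposed new method). What may go wrong: attack through the ortho carbon C4 instead of C10, closure through a boat giving the C10 epimer, or base-induced decomposition of the vinyl epoxide before ring closure. The fallback sets out from 11 and comes back at 14. It replaces the epoxide by a cyclic sulfate, a sulfonate-type leaving group that keeps the five-membered tie between O–C8 and C9 (hence the same anti geometry and chair control) and so falls within the established intramolecular para C-alkylation of phenoxides by sulfonate esters. Insertion of CO2 into 11 under zerovalent palladium catalysis (Pd(PPh3)4, CO2, THF), which proceeds with net retention at C9, should give the vinyl cyclic carbonate (4S,5R)-4-(2-{2,6-dimethyl-3-[tri(propan-2-yl)silyloxy]phenyl}ethyl)-5-ethenyl-4-methyl-1,3-dioxolan-2-one F1. Methanolysis (K2CO3, MeOH) should give the diol (3R,4S)-6-{2,6-dimethyl-3-[tri(propan-2-yl)silyloxy]phenyl}-4-methylhex-1-ene-3,4-diol F2. 1,1′-Sulfonyldiimidazole with NaH in THF should then give the cyclic sulfate (4S,5R)-4-(2-{2,6-dimethyl-3-[tri(propan-2-yl)silyloxy]phenyl}ethyl)-5-ethenyl-4-methyl-1,3,2-dioxathiolane 2,2-dioxide F3. One equivalent of n-Bu4NF in THF at high dilution would free the phenoxide, which displaces the sulfate oxygen at C9 with inversion to give tetrabutylammonium (1R,2S,8aS)-1-ethenyl-2,5,8a-trimethyl-6-oxo-1,2,3,4,6,8a-hexahydronaphthalen-2-yl sulfate F4. Brief hydrolysis of the sulfate monoester (catalytic H2SO4, moist THF, 0 °C) then gives 14.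

2. Step 5. What may go wrong: halogen–metal exchange or Wurtz-type coupling of the hindered benzylic bromide, attack through the internal allyl carbon, or erosion of the Z geometry. The fallback sets out from 5 and comes back at 8, fixing the olefin geometry by a syn carbocupration instead. Allenylmagnesium bromide (from propargyl bromide and Mg, Et2O) should propargylate 5 to [3-(but-3-yn-1-yl)-2,4-dimethylphenoxy]tri(propan-2-yl)silane F5. Deprotonation with n-BuLi and trapping with ClCO2Et gives ethyl 5-{2,6-dimethyl-3-[tri(propan-2-yl)silyloxy]phenyl}pent-2-ynoate F6. Me2CuLi in THF at −78 °C adds methyl and hydrogen syn across the alkyne, leaving the chain cis to the ester in ethyl (2Z)-5-{2,6-dimethyl-3-[tri(propan-2-yl)silyloxy]phenyl}-3-methylpent-2-enoate F7. Reduction with i-Bu2AlH in CH2Cl2 at −78 °C gives 8.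

3. Step 16. What may go wrong: slow oxidative addition or polymerisation of the chlorodiene, and hydrolysis or migration of the acetate in the basic aqueous medium. The fallback sets out from 20 (through the same borane 22) and comes back at 23, building the diene by olefination instead of delivering it as a dienyl halide. Coupling of 22 with 2-bromoprop-2-en-1-ol (PdCl2(dppf), AsPh3, Cs2CO3, DMF/THF/H2O, rt) should give (1S,2R,4aR,5R,6S,8aS)-1-{[tert-butyl(dimethyl)silyl]oxymethyl}-6-hydroxy-5-[3-(hydroxymethyl)but-3-en-1-yl]-1,4a,6-trimethyldecahydronaphthalen-2-yl acetate F8. Allylic oxidation with MnO2 in CH2Cl2 gives (1S,2R,4aR,5R,6S,8aS)-1-{[tert-butyl(dimethyl)silyl]oxymethyl}-5-(3-formylbut-3-en-1-yl)-6-hydroxy-1,4a,6-trimethyldecahydronaphthalen-2-yl acetate F9. Wittig methylenation (Ph3PCH3Br, KN(SiMe3)2, THF, −78 °C) gives 23.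

Further compounds
F1 | step 10 | (4S,5R)-4-(2-{2,6-dimethyl-3-[tri(propan-2-yl)silyloxy]phenyl}ethyl)-5-ethenyl-4-methyl-1,3-dioxolan-2-one | Cc1ccc(O[Si](C(C)C)(C(C)C)C(C)C)c(C)c1CC[C@]1(C)OC(=O)O[C@@H]1C=C
F2 | step 10 | (3R,4S)-6-{2,6-dimethyl-3-[tri(propan-2-yl)silyloxy]phenyl}-4-methylhex-1-ene-3,4-diol | Cc1ccc(O[Si](C(C)C)(C(C)C)C(C)C)c(C)c1CC[C@](C)(O)[C@H](O)C=C
F3 | step 10 | (4S,5R)-4-(2-{2,6-dimethyl-3-[tri(propan-2-yl)silyloxy]phenyl}ethyl)-5-ethenyl-4-methyl-1,3,2-dioxathiolane 2,2-dioxide | Cc1ccc(O[Si](C(C)C)(C(C)C)C(C)C)c(C)c1CC[C@]1(C)OS(=O)(=O)O[C@@H]1C=C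
F4 | step 10 | tetrabutylammonium (1R,2S,8aS)-1-ethenyl-2,5,8a-trimethyl-6-oxo-1,2,3,4,6,8a-hexahydronaphthalen-2-yl sulfate | C=C[C@@H]1[C@]2(C)C=CC(=O)C(C)=C2CC[C@]1(C)OS(=O)(=O)[O-].CCCC[N+](CCCC)(CCCC)CCCC
F5 | step 5 | [3-(but-3-yn-1-yl)-2,4-dimethylphenoxy]tri(propan-2-yl)silane | Cc1ccc(O[Si](C(C)C)(C(C)C)C(C)C)c(C)c1CCC#C
F6 | step 5 | ethyl 5-{2,6-dimethyl-3-[tri(propan-2-yl)silyloxy]phenyl}pent-2-ynoate | Cc1ccc(O[Si](C(C)C)(C(C)C)C(C)C)c(C)c1CCC#CC(=O)OCC
F7 | step 5 | ethyl (2Z)-5-{2,6-dimethyl-3-[tri(propan-2-yl)silyloxy]phenyl}-3-methylpent-2-enoate | Cc1ccc(O[Si](C(C)C)(C(C)C)C(C)C)c(C)c1CC/C(C)=C\C(=O)OCC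
F8 | step 16 | (1S,2R,4aR,5R,6S,8aS)-1-{[tert-butyl(dimethyl)silyl]oxymethyl}-6-hydroxy-5-[3-(hydroxymethyl)but-3-en-1-yl]-1,4a,6-trimethyldecahydronaphthalen-2-yl acetate | C=C(CO)CC[C@@H]1[C@]2(C)CC[C@@H](OC(C)=O)[C@](C)(CO[Si](C)(C)C(C)(C)C)[C@H]2CC[C@]1(C)O
F9 | step 16 | (1S,2R,4aR,5R,6S,8aS)-1-{[tert-butyl(dimethyl)silyl]oxymethyl}-5-(3-formylbut-3-en-1-yl)-6-hydroxy-1,4a,6-trimethyldecahydronaphthalen-2-yl acetate | C=C(C=O)CC[C@@H]1[C@]2(C)CC[C@@H](OC(C)=O)[C@](C)(CO[Si](C)(C)C(C)(C)C)[C@H]2CC[C@]1(C)O
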